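The data were computed for substances that don't exist; noise was put on by code.

Does dilution or heat change the share of E lost on the way to Q, and which flasks have finished when they are read?

| setting | epsilon | eta | ochre | violet | red | amber |
|---|---|---|---|---|---|---|
| E | 0.035 M | 0.079 M | 0.025 M | 0.050 M | 0.025 M | 0.050 M |
| Z | 0.1 mol% | 0.1 mol% | 0.1 mol% | 0.1 mol% | 0.1 mol% | 0.1 mol% |
| temperature | 78 °C | 94 °C | 100 °C | 70 °C | 70 °C | 100 °C |
| remark | run made earlier | run made earlier |  |  |  |  |
| time |  |  | 30 h | 30 h | 30 h | 30 h |

| run | time / h | Q / % | E / % |
|---|---|---|---|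
| epsilon | 8.00 | 44.5 | 36.9 |
| epsilon | 15.0 | 67.9 | 10.9 |
| epsilon | 25.0 | 76.6 | 2.5 |
| epsilon | 30.0 | 78.2 | 0.1 |
| epsilon | 40.0 | 77.9 | 0.6 |
| eta | 1.33 | 33.7 | 42.7 |
| eta | 2.00 | 47.2 | 26.9 |
| eta | 3.00 | 59.1 | 12.1 |
| eta | 5.00 | 69.5 | 3.0 |
| eta | 10.0 | 72.0 | 0.9 |
| eta | 15.0 | 70.0 | 1.0 |

(readings scatter by 1 percentage point)

* all flasks from highest to lowest amount of Q, in percent of the E charged, at 30 h (ochre / violet / red / amber)
* the same order at 3.0 h (ochre / violet / red / amber)
* the amount of Q, in percent of the E charged of the flask you put first, at 30 h
* the amount of Q, in percent of the E charged of the flask you put last, at 30 h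

- the numbers in the tables scatter with a standard deviation of 1 percentage point

My zero is a flask that loses nothing. Against it the epsilon plateau misses 22.0% and the eta plateau 29.0%. Q+E stops falling once E is low, so the loss seems to need much E.

But Z is charged in mol%, so [Z] rises with [E]. If the Q path were first order in both, dilution would cancel from the selectivity and heat would have to explain the plateaus. I check this in eta, taking Q made per hour per unit of mean E. That gives 0.355 h⁻¹ early and 0.689 h⁻¹ late, more at low E, which looks like saturation of the catalyst.

An induction period would lower the early figure too, and both runs change heat and charge together, so this is a choice, not a proof. I choose the charge. The dilution exponent, the power of [E] at the start to which the missing share is proportional at fixed mol%, is 0.342. It puts the plateau at 80.4% for ochre and red, and at 75.2% for amber and violet.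

Plateaus are not yet readings, though. Epsilon needs 15.0 h to bring E down to 10.9%, and eta needs 3.00 h to reach about the same. Taking out the charge, that is a factor of 2.22 in time between 94 °C and 78 °C. 70 °C lies half as far below epsilon as eta lies above it, so I use the square root of that factor. Red then needs 31.3 h and violet 15.6 h, and red is still unfinished at 30 h. My order at 30 h is ochre, amber, violet, red, with violet just below amber.

The forecast parts from me here. It holds that “selectivity should depend on temperature rather than dilution” and gives violet > red > ochre > amber at 30 h, with 80% first and 69% last, and amber > ochre > violet > red at 3.0 h, the order I also expect there.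

The flasks give ochre > amber > violet > red at 30 h, with ochre at 80.6% and red at 66.8%, and amber > ochre > violet > red at 3.0 h.

    2 E → G (k = 0.0550 M⁻¹ min⁻¹, Ea = 73.0 kJ mol⁻¹)
    E + Z → X (k = 320 M⁻¹ min⁻¹, Ea = 52.0 kJ mol⁻¹)
    L → Z + Q (k = 11.0 min⁻¹, Ea = 91.0 kJ mol⁻¹)
    X → L (k = 81.0 min⁻¹, Ea = 101 kJ mol⁻¹)
    (constants at 100 °C)

Taking the reaction of two E to G away lifts ochre from 80.6% to >99.9%, so that reaction is the main reason for its shortfall. Ochre's 80.6% stands against the 80.4% from the exponent 0.342. Red, with ochre's charge at 70 °C, holds 66.8% at 30.0 h and reaches 81.4% at 300 h, against the same 80.4%.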